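## Analysis of the target

Numbering used for the target and for every intermediate: C1 carries the C7H2–OBz arm, C2 is the olefinic CH, and C3, C4, C5 and C6 carry O3, O4, O5 and O6.

Compound 19 is a single cyclohexene ring with a trisubstituted C1=C2 double bond. The other four ring carbons, C3–C6, are contiguous oxygen-bearing stereocentres of configuration (3R,4S,5R,6S). O4 and O5 are cis; O3 is trans to O4 and O6 is trans to O5, so O3 and O6 share the face opposite the O4/O5 pair. Five oxygens must be told apart: O7 (primary, allylic) and O5 (secondary) are benzoylated, while O3, O4 and O6 stay free, and O4 and O5 sit in nearly mirror-related surroundings. The sensitive points are the O5 benzoate, which can migrate to the cis O4 under base, the two allylic alcohols, and the tendency of such polyoxygenated cyclohexenes to lose water and aromatise. The difficulty therefore lies in absolute configuration and oxygen differentiation, not in the carbon skeleton. The plan rests on the C4–C5 cis-diol flanked by anti oxygens at C3 and C6: this is the pattern obtained when an arene cis-dihydrodiol takes up a 1,4-dioxygen unit on the face away from its diol.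

## Retrosynthetic reasoning

**O5–acyl bond (19 ⇒ 16 + 17).** The secondary benzoate is removed last. O4/O5 is the only cis-vicinal pair in 16, so only it can close a five-membered cyclic orthobenzoate (18) with 17. Acidic opening of 18 leaves the acyl group on the axial oxygen. The C1 substituent forces O6 pseudoaxial by A(1,2) strain, which makes the trans-related O5 axial, so the ester should stay on O5. The late timing keeps the migration-prone cis hydroxy-benzoate away from every basic step.

**C6–H bond (16 ⇒ 15).** The C6 carbinol is traced to a ketone. A hydride delivered from the lower face, where the free O4 and O5 hydroxyls of 15 sit, gives O6 on the upper face, trans to O5. The reduction must therefore be hydroxyl-directed and must come after the diol is unmasked; an undirected reduction next to a cis-fused dioxolane would attack from the other face.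

**Protecting groups (15 ⇒ 14).** The O4/O5 acetonide and the O3 silyl ether are removed together by acid hydrolysis, so the protection of O3 costs one step, not two. The O7 benzoate of 14 is stable to these conditions.

**O7–acyl bond (14 ⇒ 12 + 13).** The primary benzoate is installed while O7 is the only free hydroxyl, so no selectivity question arises. Having O7 capped before the ketone reduction also removes an in-plane hydroxyl that could deliver hydride without facial bias.

**C1–C7 bond (12 ⇒ 10 + 11).** The hydroxymethyl carbon is cut from the α-carbon of the enone. The C6 ketone of 10 polarises the C1=C2 bond so that C1 becomes nucleophilic after reversible amine addition at C2 (Morita–Baylis–Hillman reaction with 11). This is the reason for keeping C6 at the ketone level so far.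

**O3–Si bond (10 ⇒ 8 + 9).** O3 is silylated so that the hydroxymethylation and the O7 benzoylation see no competing hydroxyl.

**C3–O and C6–O bonds (8 ⇒ 5 + 2).** Both oxygens come from one molecule of 2 in its singlet state, added across the diene termini of 5 on the face opposite the dioxolane (endoperoxide 6). Reductive cleavage of the O–O bond gives the C3 alcohol and, at the bromine-bearing terminus, a geminal bromohydrin (7) that collapses to the C6 ketone. The bromine thus turns two equivalent oxygens into an alcohol and a ketone.

**Acetonide (5 ⇒ 3 + 4).** The cis-diol of 3 is tied up with 4. This stabilises the diene against dehydration and provides the facial bias for the next step.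

**C4–O and C5–O bonds (3 ⇒ 1 + 2).** The cis-diol is traced to the arene itself. No small reagent adds two oxygens cis across one aromatic π-bond and stops; an arene dioxygenase does so and sets both stereocentres in one operation from 1 and 2.

## Alternatives that were turned down

**Alternative 1:** 
- Disconnection: ring bonds C2–C3 and C1–C6, with C7 arriving as an acyl carbon.
- Forward key step: Diels–Alder reaction of (1E,3E)-buta-1,3-diene-1,4-diyl diacetate A1 with 3-(prop-2-ynoyl)-1,3-oxazolidin-2-one A2, activated by Cu(OTf)2 A3 (divalent copper) carrying a chiral bis(oxazoline) ligand. It would close the carbocycle as the cyclohexa-1,4-diene A4, with O3 and O6 cis.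
- For it: it is convergent, purely chemical, and delivers the ring, C7 and two stereocentres in one catalytic step. On these points it is stronger than the chosen route, which needs a separate hydroxymethylation and a fermentation.
- Against it: A4 is a doubly allylic bis-acetate one elimination away from an aromatic benzoate derivative, and it is formed in the presence of a Lewis acid. O3 and O6 arrive as identical acetates. The O4/O5 diol still has to be added to C4=C5 and then differentiated, and the imide must be reduced beside the esters. Enantiocontrol for an alkynoyl imide with a 1,4-diacyloxydiene is less assured.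
- Comparison: the chosen route offers every ring oxygen in a chemically distinct form (O3 alcohol, O6 ketone, O4/O5 acetonide) and a secured absolute configuration.

**Alternative 2:** 
- Disconnection: the C3–O and C6–O bonds, taken back to an aromatic ring that already holds C7.
- Forward key step: constant-current anodic bis-methoxylation of tert-butyl[(2,5-dimethoxyphenyl)methoxy]dimethylsilane A5 to the quinone bisketal A6.
- For it: the oxidation needs no reagent, is cheap and scalable, and C7 is present from the start. On cost and scale of the key step it is stronger than a whole-cell biotransformation.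
- Against it: A6 is achiral, so the key step sets no stereocentre. All four stereocentres and the absolute configuration must come later: one ketal must be hydrolysed selectively, an electron-poor C4=C5 bond must be cis-dihydroxylated enantioselectively, and two carbonyl groups must each be reduced with facial control.
- Comparison: the chosen route fixes two stereocentres absolutely in its first step and relays them to C3 and C6 by substrate control, with one carbonyl reduction instead of two.

**Alternative 3:** 
- Disconnection: ring bonds C3–C4 and C5–C6.
- Forward key step: inverse-electron-demand Diels–Alder reaction of 3-(2-oxo-2H-pyran-5-carbonyl)-1,3-oxazolidin-2-one A7 with 2,2-dimethyl-1,3-dioxole A8 under A3 and a chiral bis(oxazoline), followed by decarboxylative cycloreversion of the bridged lactone to the diene A9.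
- For it: A9 is the counterpart of 5 with C7 in place of bromine. Singlet-oxygen addition anti to the dioxolane and peroxide reduction would give O3 and O6 directly, so neither the hydroxymethylation nor the ketone reduction is needed. After the key step this alternative is shorter than the chosen route.
- Against it: the facial selectivity must be imposed by a catalyst chelated to an imide on a pyrone, for which the basis is thin. The cycloreversion needs heat, at which the ee-determining step is less selective and A9 can aromatise or add a second dioxole. The acyl-substituted diene is a poorer partner for singlet oxygen. A7 and A8 must themselves be prepared.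
- Comparison: the chosen route offers a precursor that needs no synthesis and a cis-dienediol whose configuration is fixed by the enzyme.

Key step: step 1

## Route

**Step 1**
Reactants: 1 bromobenzene; 2 dioxygen
Product: 3 (1S,2S)-3-bromocyclohexa-3,5-diene-1,2-diol
Conditions: whole cells of recombinant E. coli JM109(pDTG601) expressing toluene dioxygenase, IPTG induction, glucose feed, aerated mineral-salts medium, pH 6.8–7.2, 30 °C, 1 fed slowly; EtOAc extraction, crystallisation
Reagents that add atoms: dioxygen, O=O
Why: This is the enzymatic arene cis-dihydroxylation by a Rieske non-heme iron dioxygenase, a known reaction type for monohalobenzenes. Electrons from NADH reach the mononuclear divalent iron centre through the reductase, the ferredoxin and the Rieske [2Fe–2S] cluster; the iron binds O2 side-on and the resulting trivalent iron (hydro)peroxo species transfers both oxygen atoms to the same face of the C2–C3 π-bond of 1, so the two new C–O bonds are cis by mechanism. No ring is closed; the arene is dearomatised once and leaves the active site as the diene. Both new stereocentres (C1 and C2 of 3, the later C5 and C4) are controlled by the enzyme pocket, which seats the bromine in a hydrophobic niche and presents one enantioface of the ortho/meta bond to the iron–oxygen unit. The step needs 2,3- over 3,4- or ipso attack and a single enantioface; the substrate has no bias of its own, and both are secured by this binding mode. Over-oxidation to the catechol is avoided because the host lacks the cis-diol dehydrogenase, and NADH is recycled by the glucose metabolism of the cells and so acts as a catalyst. The substrate is fed at a limiting rate because it is toxic to the cells.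

**Step 2**
Reactants: 3 (1S,2S)-3-bromocyclohexa-3,5-diene-1,2-diol; 4 2,2-dimethoxypropane
Product: 5 (3aS,7aS)-4-bromo-2,2-dimethyl-3a,7a-dihydro-1,3-benzodioxole
Conditions: 2,2-dimethoxypropane, p-toluenesulfonic acid monohydrate (cat.), acetone, rt, short reaction time; Et3N quench
Reagents that add atoms: 2,2-dimethoxypropane, COC(C)(C)OC
Why: Acid-catalysed transketalisation closes the dioxolane on the cis-diol without touching a stereocentre; the short contact time and basic quench guard against dehydration to bromophenol, and 5 is used at once because such dienes dimerise by Diels–Alder reaction on storage.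

**Step 3**
Reactants: 5 (3aS,7aS)-4-bromo-2,2-dimethyl-3a,7a-dihydro-1,3-benzodioxole; 2 dioxygen
Product: 8 (3aS,7R,7aS)-7-hydroxy-2,2-dimethyl-7,7a-dihydro-1,3-benzodioxol-4(3aH)-one, via bromo endoperoxide 6 (not isolated), via gem-bromohydrin 7 (not isolated)
Conditions: O2, 5,10,15,20-tetraphenylporphyrin (cat.), visible light, CH2Cl2, −78 °C; then thiourea (2.2 equiv), MeOH, −78 °C to rt
Reagents that add atoms: dioxygen, O=O
Why: Photosensitised singlet-oxygen [4+2] cycloaddition to the cisoid diene occurs on the face opposite the dioxolane, which sets C3 (O3 anti to O4/O5); thiourea then reduces the O–O bond and the bromohydrin at C6 loses HBr to give the ketone. This is a known sequence for halodiene acetonides.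

**Step 4**
Reactants: 8 (3aS,7R,7aS)-7-hydroxy-2,2-dimethyl-7,7a-dihydro-1,3-benzodioxol-4(3aH)-one; 9 tert-butyldimethylsilyl chloride
Product: 10 (3aS,7R,7aR)-7-{[tert-butyl(dimethyl)silyl]oxy}-2,2-dimethyl-7,7a-dihydro-1,3-benzodioxol-4(3aH)-one
Conditions: TBSCl, imidazole, DMF, 0 °C to rt
Reagents that add atoms: tert-butyldimethylsilyl chloride, CC(C)(C)[Si](C)(C)Cl
Why: Standard imidazole-mediated silylation of the only hydroxyl; it masks O3 for the next two steps and the group is lost later together with the acetonide.

**Step 5**
Reactants: 10 (3aS,7R,7aR)-7-{[tert-butyl(dimethyl)silyl]oxy}-2,2-dimethyl-7,7a-dihydro-1,3-benzodioxol-4(3aH)-one; 11 formaldehyde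
Product: 12 (3aS,7R,7aR)-7-{[tert-butyl(dimethyl)silyl]oxy}-5-(hydroxymethyl)-2,2-dimethyl-7,7a-dihydro-1,3-benzodioxol-4(3aH)-one
Conditions: 37% aq. HCHO, 4-(dimethylamino)pyridine (0.5 equiv), THF–H2O, rt
Reagents that add atoms: formaldehyde, C=O
Why: Morita–Baylis–Hillman reaction: the amine adds to C2, the resulting enolate attacks formaldehyde through C1, and loss of the amine restores the enone; no stereocentre is formed, and C5 cannot epimerise because that would give a trans-fused dioxolane.

**Step 6**
Reactants: 12 (3aS,7R,7aR)-7-{[tert-butyl(dimethyl)silyl]oxy}-5-(hydroxymethyl)-2,2-dimethyl-7,7a-dihydro-1,3-benzodioxol-4(3aH)-one; 13 benzoyl chloride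
Product: 14 [(3aS,7R,7aR)-7-{[tert-butyl(dimethyl)silyl]oxy}-2,2-dimethyl-4-oxo-3a,4,7,7a-tetrahydro-1,3-benzodioxol-5-yl]methyl benzoate
Conditions: BzCl, pyridine, CH2Cl2, 0 °C
Reagents that add atoms: benzoyl chloride, O=C(Cl)c1ccccc1
Why: Acylation of the only free hydroxyl with an acid chloride; no nucleophilic acylation catalyst is added, so that the product, an allylic ester on an enone, is not exposed to SN2′ attack.

**Step 7**
Reactants: 14 [(3aS,7R,7aR)-7-{[tert-butyl(dimethyl)silyl]oxy}-2,2-dimethyl-4-oxo-3a,4,7,7a-tetrahydro-1,3-benzodioxol-5-yl]methyl benzoate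
Product: 15 [(3R,4S,5S)-3,4,5-trihydroxy-6-oxocyclohex-1-en-1-yl]methyl benzoate
Conditions: CF3CO2H–H2O (9:1), 0 °C to rt; evaporation with toluene
Reagents that add atoms: none
Why: Acid hydrolysis removes the acetonide and the silyl ether in one operation while the benzoate survives; the electron-poor enone disfavours ionisation at allylic C3, and keeping the temperature at or below rt limits enolisation towards C5.

**Step 8**
Reactants: 15 [(3R,4S,5S)-3,4,5-trihydroxy-6-oxocyclohex-1-en-1-yl]methyl benzoate
Product: 16 [(3R,4S,5R,6S)-3,4,5,6-tetrahydroxycyclohex-1-en-1-yl]methyl benzoate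
Conditions: Me4NBH(OAc)3 (5 equiv), MeCN–AcOH (1:1), −30 °C to 0 °C; MeOH co-evaporation
Reagents that add atoms: none
Why: Evans–Saksena hydroxyl-directed reduction: the β-hydroxyl at C4 (lower face, axial in the reactive conformer) exchanges for acetate on boron and delivers hydride intramolecularly through a six-membered chair-like transition state to the lower face of C6, so O6 should appear on the upper face, anti to O4 and trans to O5 (6S). The reagent is not expected to touch the ester or the C=C bond.

**Step 9**
Reactants: 16 [(3R,4S,5R,6S)-3,4,5,6-tetrahydroxycyclohex-1-en-1-yl]methyl benzoate; 17 trimethyl orthobenzoate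
Product: 19 [(3R,4S,5R,6S)-5-(benzoyloxy)-3,4,6-trihydroxycyclohex-1-en-1-yl]methyl benzoate (CNP0198957.1), via cyclic methyl orthobenzoate 18 (not isolated)
Conditions: PhC(OMe)3 (1.2 equiv), camphor-10-sulfonic acid (cat.), MeCN, rt; then 80% aq. AcOH, rt
Reagents that add atoms: trimethyl orthobenzoate, COC(OC)(OC)c1ccccc1; water, O
Why: Orthoester exchange closes the 2-methoxy-2-phenyl-1,3-dioxolane only on the cis O4/O5 pair, and acid hydrolysis through the dioxolan-2-ylium ion and the hemiorthoester opens it with the acyl group retained on the axial oxygen (known regioselective orthoester opening of cis-diols). A(1,2) strain with the C1 substituent makes O6 pseudoaxial and therefore O5 axial, so the benzoate should remain on O5; no stereocentre is changed.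

## Compound list

1 | bromobenzene | Brc1ccccc1 | starting material
2 | dioxygen | O=O | starting material
3 | (1S,2S)-3-bromocyclohexa-3,5-diene-1,2-diol | BrC1=CC=C[C@H](O)[C@@H]1O | intermediate
4 | 2,2-dimethoxypropane | COC(C)(C)OC | starting material
5 | (3aS,7aS)-4-bromo-2,2-dimethyl-3a,7a-dihydro-1,3-benzodioxole | BrC1=CC=C[C@@H]2OC(C)(C)O[C@@H]21 | intermediate
6 | bromo endoperoxide: 1-bromo-cis-7,8-(isopropylidenedioxy)-2,3-dioxabicyclo[2.2.2]oct-5-ene, O–O bridge from C3 to C6 on the face opposite the dioxolane | Br[C@@]12C=C[C@@H](OO1)[C@@H]3OC(C)(C)O[C@@H]32 | intermediate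
7 | gem-bromohydrin: (3aS,7R,7aS)-4-bromo-2,2-dimethyl-3a,4,7,7a-tetrahydro-1,3-benzodioxole-4,7-diol, both hydroxyls on the face opposite the dioxolane | Br[C@]1(O)C=C[C@@H](O)[C@@H]2OC(C)(C)O[C@@H]21 | intermediate
8 | (3aS,7R,7aS)-7-hydroxy-2,2-dimethyl-7,7a-dihydro-1,3-benzodioxol-4(3aH)-one | O=C1C=C[C@@H](O)[C@@H]2OC(C)(C)O[C@@H]21 | intermediate
9 | tert-butyldimethylsilyl chloride | CC(C)(C)[Si](C)(C)Cl | starting material
10 | (3aS,7R,7aR)-7-{[tert-butyl(dimethyl)silyl]oxy}-2,2-dimethyl-7,7a-dihydro-1,3-benzodioxol-4(3aH)-one | O=C1C=C[C@@H](O[Si](C)(C)C(C)(C)C)[C@@H]2OC(C)(C)O[C@@H]21 | intermediate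
11 | formaldehyde | C=O | starting material
12 | (3aS,7R,7aR)-7-{[tert-butyl(dimethyl)silyl]oxy}-5-(hydroxymethyl)-2,2-dimethyl-7,7a-dihydro-1,3-benzodioxol-4(3aH)-one | O=C1C(CO)=C[C@@H](O[Si](C)(C)C(C)(C)C)[C@@H]2OC(C)(C)O[C@@H]21 | intermediate
13 | benzoyl chloride | O=C(Cl)c1ccccc1 | starting material
14 | [(3aS,7R,7aR)-7-{[tert-butyl(dimethyl)silyl]oxy}-2,2-dimethyl-4-oxo-3a,4,7,7a-tetrahydro-1,3-benzodioxol-5-yl]methyl benzoate | O=C(OCC1=C[C@@H](O[Si](C)(C)C(C)(C)C)[C@@H]2OC(C)(C)O[C@@H]2C1=O)c1ccccc1 | intermediate
15 | [(3R,4S,5S)-3,4,5-trihydroxy-6-oxocyclohex-1-en-1-yl]methyl benzoate | O=C(OCC1=C[C@@H](O)[C@H](O)[C@H](O)C1=O)c1ccccc1 | intermediate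
16 | [(3R,4S,5R,6S)-3,4,5,6-tetrahydroxycyclohex-1-en-1-yl]methyl benzoate | O=C(OCC1=C[C@@H](O)[C@H](O)[C@H](O)[C@H]1O)c1ccccc1 | intermediate
17 | trimethyl orthobenzoate | COC(OC)(OC)c1ccccc1 | starting material
18 | cyclic methyl orthobenzoate of 16: cis-fused 2-methoxy-2-phenyl-1,3-dioxolane across O4 and O5, O3 and O6 free, ring configuration as in 16, both epimers at the orthoester carbon | O=C(OCC1=C[C@@H](O)[C@@H]2OC(OC)(c3ccccc3)O[C@@H]2[C@H]1O)c1ccccc1 | intermediate
19 | [(3R,4S,5R,6S)-5-(benzoyloxy)-3,4,6-trihydroxycyclohex-1-en-1-yl]methyl benzoate (CNP0198957.1) | O=C(OCC1=C[C@@H](O)[C@H](O)[C@H](OC(=O)c2ccccc2)[C@H]1O)c1ccccc1 | target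

## Step count and least certain steps

Total step count: 9. Longest linear sequence: 9 steps, from bromobenzene 1.

**Step 1 (key step).** 
- What may go wrong: the substrate poisons the cells so that conversion stalls at low titre, the plasmid-borne activity is lost during growth, or 3 dehydrates to bromophenols if the broth or the extract turns acidic.
- Fallback: a chemical route with enantioselective desymmetrisation that sets out from dioxygen 2, not from 1, and comes back to the route at 8.
- Commercial cyclohexa-1,4-diene F1 is mono-dihydroxylated (OsO4 cat., N-methylmorpholine N-oxide) to meso cis-cyclohex-4-ene-1,2-diol F2. With 4 and acid this gives (3aR,7aS)-2,2-dimethyl-3a,4,7,7a-tetrahydro-1,3-benzodioxole F3.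
- Bromine addition gives the racemic trans-5,6-dibromide F4, and double dehydrobromination with DBU gives the meso diene (3aR,7aS)-2,2-dimethyl-3a,7a-dihydro-1,3-benzodioxole F5.
- Singlet oxygen 2 adds anti to the dioxolane to give the meso endoperoxide F6. A cinchona-alkaloid-catalysed enantioselective Kornblum–DeLaMare rearrangement, which removes one of the two enantiotopic bridgehead protons, should then give 8; the pseudoenantiomeric catalyst is chosen to match, and the ee is upgraded by crystallisation if needed.

**Step 9.** 
- What may go wrong: the acyl group may end on O4 if the reacting half-chair places O4 and not O5 axial, the benzoate may migrate across the cis pair during hydrolysis, or the orthoester may exchange onto O3 or O6.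
- Fallback: sets out from 16 and comes back at 19, with the opposite positional rule. Compound 16 is heated with Bu2SnO in toluene with azeotropic removal of water to form the 4,5-O-dibutylstannylene acetal F7, which is treated with benzoyl chloride 13 at 0 °C.
- Stannylene activation delivers the acyl group to the equatorial oxygen of a cis pair, whereas orthoester opening leaves it on the axial one, so this fallback answers the case in which the conformational preference turns out opposite to the one assumed.

**Step 8.** 
- What may go wrong: facial selectivity may be eroded by undirected hydride attack or by delivery from a borate bound to O3 on the upper face, and the 1,2-reduction of the conjugated ketone may be sluggish.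
- Fallback: reduction from the convex face followed by inversion; it sets out from 14 and comes back at 16.
- Luche reduction of 14 (NaBH4, CeCl3·7H2O, MeOH, −78 °C) attacks anti to the dioxolane and should give the C6-epimeric alcohol F8, with O6 cis to O5.
- Mitsunobu reaction with chloroacetic acid inverts C6 to the chloroacetate F9. Thiourea with NaHCO3 removes the chloroacetyl group selectively beside the benzoate to give the alcohol F10 with O6 on the upper face.
- The CF3CO2H–H2O treatment of step 7 then gives 16.

**Step 5.** 
- What may go wrong: the reaction may be slow, during which base-induced β-elimination of the C4 oxygen and aromatisation, or a second hydroxymethylation, can compete.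
- Fallback: sets out from 10 and comes back at 12. α-Iodination of 10 (I2, pyridine, CH2Cl2) gives the 5-iodoenone F11, and Stille coupling with (tributylstannyl)methanol (Pd(PPh3)4, zerovalent palladium, CuI co-catalyst, THF) installs the hydroxymethyl group under non-basic conditions.

## Further compounds

F1 | step 1 | cyclohexa-1,4-diene | C1=CCC=CC1
F2 | step 1 | cis-cyclohex-4-ene-1,2-diol (meso) | O[C@@H]1CC=CC[C@@H]1O
F3 | step 1 | (3aR,7aS)-2,2-dimethyl-3a,4,7,7a-tetrahydro-1,3-benzodioxole (meso) | CC1(C)O[C@@H]2CC=CC[C@@H]2O1
F4 | step 1 | trans-5,6-dibromo-2,2-dimethylhexahydro-1,3-benzodioxole with cis ring fusion (racemic, one enantiomer drawn) | CC1(C)O[C@@H]2C[C@H](Br)[C@@H](Br)C[C@@H]2O1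
F5 | step 1 | (3aR,7aS)-2,2-dimethyl-3a,7a-dihydro-1,3-benzodioxole (meso) | CC1(C)O[C@@H]2C=CC=C[C@@H]2O1
F6 | step 1 | meso endoperoxide: cis-7,8-(isopropylidenedioxy)-2,3-dioxabicyclo[2.2.2]oct-5-ene, O–O bridge anti to the dioxolane | [C@@H]12C=C[C@@H](OO1)[C@@H]3OC(C)(C)O[C@@H]32
F7 | step 9 | 4,5-O-dibutylstannylene acetal of 16 | O=C(OCC1=C[C@@H](O)[C@@H]2O[Sn](CCCC)(CCCC)O[C@@H]2[C@H]1O)c1ccccc1
F8 | step 8 | C6-epimeric alcohol from 14, C6 hydroxyl cis to the dioxolane, silyl ether and acetonide retained | O=C(OCC1=C[C@@H](O[Si](C)(C)C(C)(C)C)[C@@H]2OC(C)(C)O[C@@H]2[C@@H]1O)c1ccccc1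
F9 | step 8 | C6 chloroacetate with inverted configuration, O6 trans to the dioxolane | O=C(OCC1=C[C@@H](O[Si](C)(C)C(C)(C)C)[C@@H]2OC(C)(C)O[C@@H]2[C@H]1OC(=O)CCl)c1ccccc1
F10 | step 8 | C6 alcohol with O6 trans to the dioxolane, silyl ether and acetonide retained | O=C(OCC1=C[C@@H](O[Si](C)(C)C(C)(C)C)[C@@H]2OC(C)(C)O[C@@H]2[C@H]1O)c1ccccc1
F11 | step 5 | (3aS,7R,7aR)-7-{[tert-butyl(dimethyl)silyl]oxy}-5-iodo-2,2-dimethyl-7,7a-dihydro-1,3-benzodioxol-4(3aH)-one | O=C1C(I)=C[C@@H](O[Si](C)(C)C(C)(C)C)[C@@H]2OC(C)(C)O[C@@H]21
A1 | alternative 1 | (1E,3E)-buta-1,3-diene-1,4-diyl diacetate | CC(=O)O/C=C/C=C/OC(C)=O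
A2 | alternative 1 | 3-(prop-2-ynoyl)-1,3-oxazolidin-2-one | C#CC(=O)N1CCOC1=O
A3 | alternative 1 | Cu(OTf)2, copper bis(trifluoromethanesulfonate) | [Cu+2].[O-]S(=O)(=O)C(F)(F)F.[O-]S(=O)(=O)C(F)(F)F
A4 | alternative 1 | 3-{[(3S,6R)-3,6-bis(acetyloxy)cyclohexa-1,4-dien-1-yl]carbonyl}-1,3-oxazolidin-2-one | O=C(N1CCOC1=O)C1=C[C@@H](OC(C)=O)C=C[C@H]1OC(C)=O
A5 | alternative 2 | tert-butyl[(2,5-dimethoxyphenyl)methoxy]dimethylsilane | COc1ccc(OC)c(CO[Si](C)(C)C(C)(C)C)c1
A6 | alternative 2 | tert-butyldimethyl[(3,3,6,6-tetramethoxycyclohexa-1,4-dien-1-yl)methoxy]silane | COC1(OC)C=CC(OC)(OC)C(CO[Si](C)(C)C(C)(C)C)=C1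
A7 | alternative 3 | 3-(2-oxo-2H-pyran-5-carbonyl)-1,3-oxazolidin-2-one | O=C1C=CC(C(=O)N2CCOC2=O)=CO1
A8 | alternative 3 | 2,2-dimethyl-1,3-dioxole | CC1(C)OC=CO1
A9 | alternative 3 | 3-{[(3aR,7aS)-2,2-dimethyl-3a,7a-dihydro-1,3-benzodioxol-5-yl]carbonyl}-1,3-oxazolidin-2-one | C1=C(C(=O)N2CCOC2=O)C=C[C@@H]3OC(C)(C)O[C@H]13
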